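Everything rests on cutting the isoflavan at C3–C1′ and C4–C4a, so that C3–C4 comes from a vinylboronate and both aryl rings are attached in one enantioselective palladium-catalysed conjunctive coupling. The step exploits the vicinal pattern in which C3 carries ring B and C4 carries ring A: ring B migrates from boron to C3 while the ring A arylpalladium bonds C4, which sets the single stereocentre (C3) and leaves a C3–B bond for one-carbon extension to C2. The precursor is the lithium ate complex of vinylboronic pinacol ester with a MOM-directed ring B aryllithium, met by a benzyl-protected ring A bromide. Mitsunobu closure of ring C and late quinone formation finish the route.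

Key step: step 4

Numbering used: chroman O1, C2, C3, C4, C4a, C5–C8, C8a; ring A is the benzo ring, ring C the pyran ring, ring B the aryl (later quinone) ring on C3 with atoms C1′–C6′. The target SMILES corresponds to the (3S) isomer.

Assumption: ligand L = (Rp,Rp)-1,1′-bis(diphenylphosphino)-2,2′-bis[(S)-α-(dimethylamino)benzyl]ferrocene (MandyPhos, C52H50FeN2P2) is taken as the enantiomer that leads to (S)-9; if a pilot run shows the opposite sense, its commercially available mirror image replaces it and nothing else changes.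

Step 1
Reactants: 1 2,3-dimethoxyphenol
Product: 2 1,2-dimethoxy-3-(methoxymethoxy)benzene
Conditions: NaH, MOMCl, THF, 0 °C → rt
Reagents that add atoms: chloromethyl methyl ether, COCCl
Why: Williamson-type O-alkylation of the sodium phenoxide with the reactive α-chloro ether installs the MOM group, which later directs ortho-lithiation and stays orthogonal to the benzyl ether on ring A.

Step 2
Reactants: 3 2,3,4-trimethoxyphenol
Product: 4 6-bromo-2,3,4-trimethoxyphenol
Conditions: NBS (1.0 equiv), CH2Cl2, 0 °C, dark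
Reagents that add atoms: N-bromosuccinimide, O=C1CCC(=O)N1Br
Why: Electrophilic aromatic bromination, in which the free hydroxyl is the strongest activator and has its para and one ortho position blocked, so the single open ortho carbon (C6) should be brominated, while the non-polar solvent and low temperature hold back attack on the methoxy-activated C5 and oxidation to a quinone.

Step 3
Reactants: 4 6-bromo-2,3,4-trimethoxyphenol
Product: 5 1-(benzyloxy)-6-bromo-2,3,4-trimethoxybenzene
Conditions: BnBr, K2CO3, DMF, rt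
Reagents that add atoms: benzyl bromide, BrCc1ccccc1
Why: Williamson ether synthesis on the phenoxide gives a benzyl ether that tolerates the organolithium, palladium, carbenoid and peroxide steps and is later removed by hydrogenolysis without touching the MOM group.

Step 4
Reactants: 2 1,2-dimethoxy-3-(methoxymethoxy)benzene; 6 vinylboronic acid pinacol ester; 5 1-(benzyloxy)-6-bromo-2,3,4-trimethoxybenzene
Product: 9 (S)-2-{2-[2-(benzyloxy)-3,4,5-trimethoxyphenyl]-1-[3,4-dimethoxy-2-(methoxymethoxy)phenyl]ethyl}-4,4,5,5-tetramethyl-1,3,2-dioxaborolane, via aryllithium 7 (not isolated), via lithium vinylboron ate complex 8 (not isolated)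
Conditions: 2 (1.3 equiv), n-BuLi (1.2 equiv), THF, 0 °C; 6 (1.2 equiv), 0 °C → rt; then Pd(OAc)2 (3 mol%), ligand L (3.6 mol%), NaOTf (2 equiv), 5 (1.0 equiv), THF, 60 °C
Reagents that add atoms: none
Why: Zerovalent palladium formed from Pd(OAc)2 and ligand L inserts into the C–Br bond of 5 and, once NaOTf has removed bromide, the cationic divalent arylpalladium binds the vinyl group of ate complex 8, so that ring B shifts from boron to the α-carbon anti to the metal while palladium bonds the β-carbon, and reductive elimination then forms C4–C4a. The closest known reaction type is the palladium-catalysed enantioselective conjunctive cross-coupling of vinylboron ate complexes with aryl halides, a known three-component process used here on a new pair of ortho-alkoxy aryl partners. No ring is closed: the two skeletal bonds C3–C1′ and C4–C4a are made in an open chain. The C3 stereocentre is set under catalyst control, the chiral ferrocenyl bisphosphine on palladium choosing the face of the bound alkene at which migration occurs, and the secondary benzylic C–B bond is configurationally stable afterwards. The step needs aryl migration to outrun pinacol-oxygen migration, direct Suzuki transfer and β-hydride loss; the good migrating ability of the electron-rich aryl group, the four-coordinate pinacol boronate, the wide-bite-angle ligand and halide scavenging should secure this. Generating 7 by deprotonation (directed ortho-metalation by the OMOM group, only butane as by-product) with n-BuLi as the limiting reagent keeps lithium halide and any butyl ate complex out of the flask.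

Step 5
Reactants: 9 (S)-2-{2-[2-(benzyloxy)-3,4,5-trimethoxyphenyl]-1-[3,4-dimethoxy-2-(methoxymethoxy)phenyl]ethyl}-4,4,5,5-tetramethyl-1,3,2-dioxaborolane
Product: 12 (S)-3-[2-(benzyloxy)-3,4,5-trimethoxyphenyl]-2-[3,4-dimethoxy-2-(methoxymethoxy)phenyl]propan-1-ol, via chloromethyl boron ate complex 10 (not isolated), via homologated pinacol boronate 11 (not isolated)
Conditions: BrCH2Cl, n-BuLi, THF, −78 °C → rt; then 3 M NaOH, 30% H2O2, 0 °C → rt
Reagents that add atoms: bromochloromethane, ClCBr; hydrogen peroxide, OO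
Why: Matteson homologation, in which chloromethyllithium made in situ adds to boron and the benzylic carbon C3 migrates to the CH2 group with loss of chloride and retention of configuration, after which alkaline peroxide oxidises the new primary C–B bond (C3 no longer bears boron and cannot be affected) to give C2 as CH2OH.

Step 6
Reactants: 12 (S)-3-[2-(benzyloxy)-3,4,5-trimethoxyphenyl]-2-[3,4-dimethoxy-2-(methoxymethoxy)phenyl]propan-1-ol
Product: 13 6-{(2S)-2-[3,4-dimethoxy-2-(methoxymethoxy)phenyl]-3-hydroxypropyl}-2,3,4-trimethoxyphenol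
Conditions: H2 (1 atm), 10% Pd/C, EtOAc, rt
Reagents that add atoms: none
Why: Catalytic hydrogenolysis of the benzyl aryl ether under neutral conditions frees the ring A phenol and leaves the MOM acetal, the methyl ethers and the stereocentre untouched.

Step 7
Reactants: 13 6-{(2S)-2-[3,4-dimethoxy-2-(methoxymethoxy)phenyl]-3-hydroxypropyl}-2,3,4-trimethoxyphenol
Product: 14 (3S)-3-[3,4-dimethoxy-2-(methoxymethoxy)phenyl]-6,7,8-trimethoxychroman
Conditions: PPh3, DIAD, THF, 0 °C → rt
Reagents that add atoms: none
Why: Intramolecular Mitsunobu etherification, in which the ring A phenol displaces the activated primary alcohol in a 6-exo-tet closure of ring C (O1–C2); C3 is not the reacting carbon and keeps its configuration, and the ring B oxygen is still masked so no five-membered ether can form.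

Step 8
Reactants: 14 (3S)-3-[3,4-dimethoxy-2-(methoxymethoxy)phenyl]-6,7,8-trimethoxychroman
Product: 15 2,3-dimethoxy-6-[(3S)-6,7,8-trimethoxychroman-3-yl]phenol
Conditions: 3 M HCl, MeOH, 40 °C
Reagents that add atoms: none
Why: Acid-catalysed acetal cleavage (transacetalisation to methanol) frees the ring B phenol, while the aryl methyl ethers and the chroman ether are stable to dilute acid.

Step 9
Reactants: 15 2,3-dimethoxy-6-[(3S)-6,7,8-trimethoxychroman-3-yl]phenol
Product: 16 abruquinone B, 2,3-dimethoxy-5-[(3S)-6,7,8-trimethoxychroman-3-yl]-1,4-benzoquinone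
Conditions: (KSO3)2NO (2.5 equiv), aq KH2PO4, acetone/H2O, rt
Reagents that add atoms: potassium nitrosodisulfonate, [K+].[K+].[O-]S(=O)(=O)N([O])S(=O)(=O)[O-]
Why: Teuber oxidation, in which one nitrosodisulfonate radical removes the phenolic hydrogen and a second adds at the unsubstituted para carbon (C5′) before elimination to the para-quinone; both ortho positions are blocked, so only the 1,4-quinone can form, and ring A and C3 are not touched.

Compound list
1 | 2,3-dimethoxyphenol | COc1cccc(O)c1OC | starting material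
2 | 1,2-dimethoxy-3-(methoxymethoxy)benzene | COCOc1cccc(OC)c1OC | intermediate
3 | 2,3,4-trimethoxyphenol | COc1ccc(O)c(OC)c1OC | starting material
4 | 6-bromo-2,3,4-trimethoxyphenol | COc1cc(Br)c(O)c(OC)c1OC | intermediate
5 | 1-(benzyloxy)-6-bromo-2,3,4-trimethoxybenzene | COc1cc(Br)c(OCc2ccccc2)c(OC)c1OC | intermediate
6 | vinylboronic acid pinacol ester | C=CB1OC(C)(C)C(C)(C)O1 | starting material
7 | [3,4-dimethoxy-2-(methoxymethoxy)phenyl]lithium | [Li]c1ccc(OC)c(OC)c1OCOC | intermediate (not isolated)
8 | lithium [3,4-dimethoxy-2-(methoxymethoxy)phenyl](vinyl)(pinacolato)borate | [Li+].C=C[B-]1(c2ccc(OC)c(OC)c2OCOC)OC(C)(C)C(C)(C)O1 | intermediate (not isolated)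
9 | (S)-2-{2-[2-(benzyloxy)-3,4,5-trimethoxyphenyl]-1-[3,4-dimethoxy-2-(methoxymethoxy)phenyl]ethyl}-4,4,5,5-tetramethyl-1,3,2-dioxaborolane | COCOc1c([C@H](Cc2cc(OC)c(OC)c(OC)c2OCc2ccccc2)B2OC(C)(C)C(C)(C)O2)ccc(OC)c1OC | intermediate
10 | lithium (chloromethyl) ate complex of 9, configuration at C3 unchanged (S) | [Li+].COCOc1c([C@H](Cc2cc(OC)c(OC)c(OC)c2OCc2ccccc2)[B-]2(CCl)OC(C)(C)C(C)(C)O2)ccc(OC)c1OC | intermediate (not isolated)
11 | 2-{(2S)-3-[2-(benzyloxy)-3,4,5-trimethoxyphenyl]-2-[3,4-dimethoxy-2-(methoxymethoxy)phenyl]propyl}-4,4,5,5-tetramethyl-1,3,2-dioxaborolane | COCOc1c([C@H](Cc2cc(OC)c(OC)c(OC)c2OCc2ccccc2)CB2OC(C)(C)C(C)(C)O2)ccc(OC)c1OC | intermediate (not isolated)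
12 | (S)-3-[2-(benzyloxy)-3,4,5-trimethoxyphenyl]-2-[3,4-dimethoxy-2-(methoxymethoxy)phenyl]propan-1-ol | COCOc1c([C@H](Cc2cc(OC)c(OC)c(OC)c2OCc2ccccc2)CO)ccc(OC)c1OC | intermediate
13 | 6-{(2S)-2-[3,4-dimethoxy-2-(methoxymethoxy)phenyl]-3-hydroxypropyl}-2,3,4-trimethoxyphenol | COCOc1c([C@H](Cc2cc(OC)c(OC)c(OC)c2O)CO)ccc(OC)c1OC | intermediate
14 | (3S)-3-[3,4-dimethoxy-2-(methoxymethoxy)phenyl]-6,7,8-trimethoxychroman | COCOc1c([C@H]2COc3c(cc(OC)c(OC)c3OC)C2)ccc(OC)c1OC | intermediate
15 | 2,3-dimethoxy-6-[(3S)-6,7,8-trimethoxychroman-3-yl]phenol | Oc1c([C@H]2COc3c(cc(OC)c(OC)c3OC)C2)ccc(OC)c1OC | intermediate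
16 | abruquinone B, 2,3-dimethoxy-5-[(3S)-6,7,8-trimethoxychroman-3-yl]-1,4-benzoquinone | COC1=C(OC)C(=O)C([C@H]2COc3c(cc(OC)c(OC)c3OC)C2)=CC1=O | target

Total step count: 9. Longest linear sequence: 8 steps (3 → 4 → 5 → 9 → 12 → 13 → 14 → 15 → 16; the ring B branch 1 → 2 joins at step 4).

Steps most likely to fail

Step 4. With an ortho-OMOM group on the migrating ring and an ortho-OBn group on the arylpalladium, the metallate shift may become slow, so that direct Suzuki-type transfer, protonation of the ate complex or poor facial discrimination take over. The fallback is an auxiliary-controlled alkylation that sets out from 2 and 5 and rejoins the route at 12.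
- Aryllithium 7, made from 2 as in step 4, is quenched with ethylene oxide (THF, −78 °C → rt) to give 2-[3,4-dimethoxy-2-(methoxymethoxy)phenyl]ethanol F1.
- F1 is oxidised with TEMPO and PhI(OAc)2 in MeCN/H2O to [3,4-dimethoxy-2-(methoxymethoxy)phenyl]acetic acid F2.
- F2 is joined to (S)-4-benzyl-2-oxazolidinone (PivCl, Et3N, LiCl, THF) to give (S)-4-benzyl-3-{[3,4-dimethoxy-2-(methoxymethoxy)phenyl]acetyl}oxazolidin-2-one F3.
- Separately, bromine–lithium exchange on 5 (n-BuLi, THF, −78 °C) gives [2-(benzyloxy)-3,4,5-trimethoxyphenyl]lithium F4, which is trapped with paraformaldehyde to give [2-(benzyloxy)-3,4,5-trimethoxyphenyl]methanol F5.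
- PBr3 (CH2Cl2, 0 °C) converts F5 into 1-(benzyloxy)-6-(bromomethyl)-2,3,4-trimethoxybenzene F6.
- The sodium enolate of F3 (NaN(SiMe3)2, THF, −78 °C) should be alkylated by F6 on the face away from the benzyl group of the auxiliary (Evans alkylation), giving (S)-4-benzyl-3-{(S)-3-[2-(benzyloxy)-3,4,5-trimethoxyphenyl]-2-[3,4-dimethoxy-2-(methoxymethoxy)phenyl]propanoyl}oxazolidin-2-one F7.
- LiBH4 (THF/MeOH, 0 °C) then releases 12.

Step 5. Addition of the short-lived carbenoid to the hindered secondary benzylic boronate may lag behind carbenoid decomposition, which would leave unhomologated material that is oxidised to the secondary alcohol, or allow a second insertion. The fallback runs from 9 to 12 by vinylation and oxidative cleavage.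
- 9 is treated with CH2=CHMgBr in THF/DMSO to form the bromomagnesium vinyl ate complex of 9 F8.
- I2 followed by NaOMe/MeOH (Zweifel olefination, retention at the migrating carbon) gives (R)-3-[3,4-dimethoxy-2-(methoxymethoxy)phenyl]-4-[2-(benzyloxy)-3,4,5-trimethoxyphenyl]but-1-ene F9.
- Ozonolysis (O3, CH2Cl2/MeOH, −78 °C, dosed to a Sudan Red 7B end point to spare the arenes) passes through (S)-3-[2-(benzyloxy)-3,4,5-trimethoxyphenyl]-2-[3,4-dimethoxy-2-(methoxymethoxy)phenyl]propanal F10.
- F10 is reduced in the same flask with NaBH4 before it can epimerise, giving 12.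

Step 9. The radical oxidation may stall or run on to over-oxidised material, the reagent is sensitive to its quality, and the electron-rich quinone may be lost on work-up. The fallback runs from 15 to 16 by the classical azo route.
- Para-coupling of 15 with freshly diazotised sulfanilic acid (aq NaOH, 0 °C) gives 4-[(E)-{4-hydroxy-2,3-dimethoxy-5-[(3S)-6,7,8-trimethoxychroman-3-yl]phenyl}diazenyl]benzenesulfonic acid F11.
- Na2S2O4 (aq, 50 °C) cleaves the N=N bond to give 4-amino-2,3-dimethoxy-6-[(3S)-6,7,8-trimethoxychroman-3-yl]phenol F12.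
- FeCl3 in dilute HCl oxidises F12 to the quinone imine, which hydrolyses to 16.

Further compounds
F1 | step 4 | 2-[3,4-dimethoxy-2-(methoxymethoxy)phenyl]ethanol | COCOc1c(CCO)ccc(OC)c1OC
F2 | step 4 | [3,4-dimethoxy-2-(methoxymethoxy)phenyl]acetic acid | COCOc1c(CC(O)=O)ccc(OC)c1OC
F3 | step 4 | (S)-4-benzyl-3-{[3,4-dimethoxy-2-(methoxymethoxy)phenyl]acetyl}oxazolidin-2-one | COCOc1c(CC(=O)N2[C@@H](Cc3ccccc3)COC2=O)ccc(OC)c1OC
F4 | step 4 | [2-(benzyloxy)-3,4,5-trimethoxyphenyl]lithium | [Li]c1cc(OC)c(OC)c(OC)c1OCc1ccccc1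
F5 | step 4 | [2-(benzyloxy)-3,4,5-trimethoxyphenyl]methanol | COc1cc(CO)c(OCc2ccccc2)c(OC)c1OC
F6 | step 4 | 1-(benzyloxy)-6-(bromomethyl)-2,3,4-trimethoxybenzene | COc1cc(CBr)c(OCc2ccccc2)c(OC)c1OC
F7 | step 4 | (S)-4-benzyl-3-{(S)-3-[2-(benzyloxy)-3,4,5-trimethoxyphenyl]-2-[3,4-dimethoxy-2-(methoxymethoxy)phenyl]propanoyl}oxazolidin-2-one | COCOc1c([C@H](Cc2cc(OC)c(OC)c(OC)c2OCc2ccccc2)C(=O)N2[C@@H](Cc3ccccc3)COC2=O)ccc(OC)c1OC
F8 | step 5 | bromomagnesium vinyl ate complex of 9 | Br[Mg+].COCOc1c([C@H](Cc2cc(OC)c(OC)c(OC)c2OCc2ccccc2)[B-]2(C=C)OC(C)(C)C(C)(C)O2)ccc(OC)c1OC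
F9 | step 5 | (R)-3-[3,4-dimethoxy-2-(methoxymethoxy)phenyl]-4-[2-(benzyloxy)-3,4,5-trimethoxyphenyl]but-1-ene | COCOc1c([C@H](Cc2cc(OC)c(OC)c(OC)c2OCc2ccccc2)C=C)ccc(OC)c1OC
F10 | step 5 | (S)-3-[2-(benzyloxy)-3,4,5-trimethoxyphenyl]-2-[3,4-dimethoxy-2-(methoxymethoxy)phenyl]propanal | COCOc1c([C@H](Cc2cc(OC)c(OC)c(OC)c2OCc2ccccc2)C=O)ccc(OC)c1OC
F11 | step 9 | 4-[(E)-{4-hydroxy-2,3-dimethoxy-5-[(3S)-6,7,8-trimethoxychroman-3-yl]phenyl}diazenyl]benzenesulfonic acid | OS(=O)(=O)c1ccc(/N=N/c2cc([C@H]3COc4c(cc(OC)c(OC)c4OC)C3)c(O)c(OC)c2OC)cc1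
F12 | step 9 | 4-amino-2,3-dimethoxy-6-[(3S)-6,7,8-trimethoxychroman-3-yl]phenol | Nc1cc([C@H]2COc3c(cc(OC)c(OC)c3OC)C2)c(O)c(OC)c1OC
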